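## Retrosynthetic overview

1. Ligupersin A ⇒ umbelliferone + drimane C11 alcohol (Mitsunobu ether). The 7-en-6-one comes from a regiodefined C6 silyl enol ether (Saegusa–Ito). Drimane numbering C1–C12 is used throughout.
2. Rings A and B form together (bonds C5–C10 and C8–C9) in one intramolecular Diels–Alder reaction of an acyclic (Z)-2-silyloxydiene / (E)-β-methyl-enoate triene. The C3 silyloxy centre controls C5, C9 and C10.
3. Triene ⇐ γ-hydroxy enone, made by C4–C5 bond formation between (6R)-6,7-epoxygeranate and a 2-silyloxypenta-1,3-diene (Lewis-acid epoxide opening at the tertiary carbon).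
4. Epoxide ⇐ methyl geranate by Shi epoxidation, which sets the only reagent-controlled stereocentre (C3).
5. Ring order: A and B simultaneously in step 4; no ring is made before or after.

Assumption: the SMILES is taken as the absolute configuration (3R,5S,9R,10S in drimane numbering), and methyl (2E)-geranate, (E)-pent-3-en-2-one, umbelliferone and the D-fructose-derived Shi ketone are taken as catalogue chemicals.

## Route

Step 1
Reactants: 1 methyl (2E)-3,7-dimethylocta-2,6-dienoate (methyl geranate)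
Product: 2 methyl (2E)-5-[(2R)-3,3-dimethyloxiran-2-yl]-3-methylpent-2-enoate
Conditions: D-fructose-derived Shi ketone (30 mol %), KHSO5 (as 2KHSO5·KHSO4·K2SO4), K2CO3, Bu4NHSO4, MeCN/CH2(OMe)2, aq. Na2B4O7 buffer (pH 10.5), 0 °C
Reagents that add atoms: potassium peroxymonosulfate, [K+].[O-]S(=O)(=O)OO
Why: Shi asymmetric epoxidation, in which the chiral dioxirane oxidises only the electron-rich trisubstituted 6,7-alkene (the enoate is inert) through the spiro transition state that gives the (6R)-epoxide, the centre that becomes C3 of the target.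

Step 2
Reactants: 3 (E)-pent-3-en-2-one
Product: 4 (E)-2-(trimethylsilyloxy)penta-1,3-diene
Conditions: TMSOTf, Et3N, Et2O, 0 °C; distillation
Reagents that add atoms: trimethylsilyl trifluoromethanesulfonate, C[Si](C)(C)OS(=O)(=O)C(F)(F)F
Why: Soft enolisation (O-silylation, then deprotonation of the α′ methyl by Et3N) gives the cross-conjugated 2-silyloxydiene; no stereocentre is formed.

Step 3
Reactants: 2 methyl (2E)-5-[(2R)-3,3-dimethyloxiran-2-yl]-3-methylpent-2-enoate; 4 (E)-2-(trimethylsilyloxy)penta-1,3-diene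
Product: 5 methyl (2E,6R,10E)-6-hydroxy-3,7,7-trimethyl-9-oxododeca-2,10-dienoate
Conditions: 4 (3 equiv), BF3·OEt2 (1.1 equiv), CH2Cl2, −78 °C; aq. NaHCO3; then 0.5 M HCl/THF, 0 °C
Reagents that add atoms: none
Why: Proposed new method: BF3 coordination polarises the trisubstituted epoxide so that the tertiary C–O bond lengthens and the terminal CH2 of the 2-silyloxydiene attacks that carbon (the enoate alkene is too electron-poor to compete), the silyl group leaves as Me3SiF to reveal the enone and the C–O stereocentre is untouched; the closest known reactions are Mukaiyama/Reetz-type tert-alkylation of silyl enol ethers with SN1-active electrophiles and Lewis-acid epoxide-initiated cyclisations terminated by silyl enol ethers, and the main competitor is the 1,2-hydride shift (Meinwald rearrangement), which excess nucleophile and −78 °C are meant to suppress.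

Step 4
Reactants: 5 methyl (2E,6R,10E)-6-hydroxy-3,7,7-trimethyl-9-oxododeca-2,10-dienoate
Product: 7 methyl (1R,2R,4aS,6R,8aR)-4,6-bis(tert-butyldimethylsilyloxy)-2,5,5,8a-tetramethyl-1,2,4a,5,6,7,8,8a-octahydronaphthalene-1-carboxylate, via bis-silyl siloxydiene 6 (not isolated)
Conditions: TBSOTf (2.6 equiv), Et3N (4 equiv), CH2Cl2, −78 to 0 °C; then PhMe, BHT, 180 °C (sealed tube)
Reagents that add atoms: tert-butyldimethylsilyl trifluoromethanesulfonate, CC(C)(C)[Si](C)(C)OS(=O)(=O)C(F)(F)F
Why: O-silylation and Z-selective α′-enol silylation give a (Z)-2-silyloxydiene that undergoes an intramolecular Diels–Alder reaction (formally an Ihara-type double Michael) with the (E)-β-methyl enoate through the ester-endo, chair-tether transition state with the C3 silyloxy group equatorial, which closes both rings at once, sets C5, C9 and C10 (trans-decalin; 10-Me, C11 and 3-O all cis; the C8 methyl cis to the ester is erased later) and fixes the C6 oxygen as a regiodefined enol ether.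

Step 5
Reactants: 7 methyl (1R,2R,4aS,6R,8aR)-4,6-bis(tert-butyldimethylsilyloxy)-2,5,5,8a-tetramethyl-1,2,4a,5,6,7,8,8a-octahydronaphthalene-1-carboxylate
Product: 8 [(1R,2S,4aS,6R,8aS)-4,6-bis(tert-butyldimethylsilyloxy)-2,5,5,8a-tetramethyl-1,2,4a,5,6,7,8,8a-octahydronaphthalen-1-yl]methanol
Conditions: i-Bu2AlH (3 equiv), CH2Cl2, −78 to −20 °C; aq. KNaC4H4O6 work-up
Reagents that add atoms: none
Why: Hydride reduction of the ester to the primary alcohol leaves the silyl ether and the silyl enol ether (which masks the C6 ketone) untouched and changes no stereocentre.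

Step 6
Reactants: 8 [(1R,2S,4aS,6R,8aS)-4,6-bis(tert-butyldimethylsilyloxy)-2,5,5,8a-tetramethyl-1,2,4a,5,6,7,8,8a-octahydronaphthalen-1-yl]methanol; 9 umbelliferone (7-hydroxy-2H-chromen-2-one)
Product: 10 7-{[(1R,2S,4aS,6R,8aS)-4,6-bis(tert-butyldimethylsilyloxy)-2,5,5,8a-tetramethyl-1,2,4a,5,6,7,8,8a-octahydronaphthalen-1-yl]methoxy}-2H-chromen-2-one
Conditions: PPh3, DIAD, PhMe, 0 to 50 °C
Reagents that add atoms: none
Why: Mitsunobu etherification of the primary alcohol with the acidic phenol (pKa about 7.8) runs under near-neutral conditions that spare the silyl enol ether and touches no stereocentre.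

Step 7
Reactants: 10 7-{[(1R,2S,4aS,6R,8aS)-4,6-bis(tert-butyldimethylsilyloxy)-2,5,5,8a-tetramethyl-1,2,4a,5,6,7,8,8a-octahydronaphthalen-1-yl]methoxy}-2H-chromen-2-one
Product: 12 ligupersin A, via 3-O-TBS-ligupersin A 11 (not isolated)
Conditions: Pd(OAc)2 (1.2 equiv), MeCN, 40 °C; filter; then 48% aq. HF, MeCN, rt
Reagents that add atoms: none
Why: Saegusa–Ito oxidation (palladation of the enol ether at C7 from the less hindered face, then syn β-hydride loss from C8) gives only the 7-en-6-one and erases C8, and HF then cleaves the hindered C3 silyl ether without base, so the trans C5 centre is not epimerised.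

## Compound list

1 | methyl (2E)-3,7-dimethylocta-2,6-dienoate (methyl geranate) | COC(=O)/C=C(\C)CCC=C(C)C | starting material
2 | methyl (2E)-5-[(2R)-3,3-dimethyloxiran-2-yl]-3-methylpent-2-enoate | COC(=O)/C=C(\C)CC[C@H]1OC1(C)C | intermediate
3 | (E)-pent-3-en-2-one | C/C=C/C(C)=O | starting material
4 | (E)-2-(trimethylsilyloxy)penta-1,3-diene | C/C=C/C(=C)O[Si](C)(C)C | intermediate
5 | methyl (2E,6R,10E)-6-hydroxy-3,7,7-trimethyl-9-oxododeca-2,10-dienoate | COC(=O)/C=C(\C)CC[C@@H](O)C(C)(C)CC(=O)/C=C/C | intermediate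
6 | methyl (2E,6R,8Z,10E)-6,9-bis(tert-butyldimethylsilyloxy)-3,7,7-trimethyldodeca-2,8,10-trienoate | COC(=O)/C=C(\C)CC[C@@H](O[Si](C)(C)C(C)(C)C)C(C)(C)/C=C(\O[Si](C)(C)C(C)(C)C)/C=C/C | intermediate
7 | methyl (1R,2R,4aS,6R,8aR)-4,6-bis(tert-butyldimethylsilyloxy)-2,5,5,8a-tetramethyl-1,2,4a,5,6,7,8,8a-octahydronaphthalene-1-carboxylate | C[C@@H]1C=C(O[Si](C)(C)C(C)(C)C)[C@@H]2C(C)(C)[C@H](O[Si](C)(C)C(C)(C)C)CC[C@@]2(C)[C@@H]1C(=O)OC | intermediate
8 | [(1R,2S,4aS,6R,8aS)-4,6-bis(tert-butyldimethylsilyloxy)-2,5,5,8a-tetramethyl-1,2,4a,5,6,7,8,8a-octahydronaphthalen-1-yl]methanol | C[C@@H]1C=C(O[Si](C)(C)C(C)(C)C)[C@@H]2C(C)(C)[C@H](O[Si](C)(C)C(C)(C)C)CC[C@@]2(C)[C@@H]1CO | intermediate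
9 | umbelliferone (7-hydroxy-2H-chromen-2-one) | Oc1ccc2ccc(=O)oc2c1 | starting material
10 | 7-{[(1R,2S,4aS,6R,8aS)-4,6-bis(tert-butyldimethylsilyloxy)-2,5,5,8a-tetramethyl-1,2,4a,5,6,7,8,8a-octahydronaphthalen-1-yl]methoxy}-2H-chromen-2-one | C[C@@H]1C=C(O[Si](C)(C)C(C)(C)C)[C@@H]2C(C)(C)[C@H](O[Si](C)(C)C(C)(C)C)CC[C@@]2(C)[C@@H]1COc1ccc2ccc(=O)oc2c1 | intermediate
11 | 7-{[(1R,4aS,6R,8aS)-6-(tert-butyldimethylsilyloxy)-2,5,5,8a-tetramethyl-4-oxo-1,4,4a,5,6,7,8,8a-octahydronaphthalen-1-yl]methoxy}-2H-chromen-2-one (3-O-TBS-ligupersin A) | CC1=CC(=O)[C@@H]2C(C)(C)[C@H](O[Si](C)(C)C(C)(C)C)CC[C@@]2(C)[C@@H]1COc1ccc2ccc(=O)oc2c1 | intermediate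
12 | ligupersin A, 7-{[(1R,4aS,6R,8aS)-6-hydroxy-2,5,5,8a-tetramethyl-4-oxo-1,4,4a,5,6,7,8,8a-octahydronaphthalen-1-yl]methoxy}-2H-chromen-2-one | CC1=CC(=O)[C@@H]2C(C)(C)[C@H](O)CC[C@@]2(C)[C@@H]1COc1ccc2ccc(=O)oc2c1 | target

## Step count and risks

Total step count: 7. Longest linear sequence: 6 (steps 1, 3, 4, 5, 6, 7; step 2 makes the reagent 4).

The three steps most likely to fail:

**Step 3 (intermolecular epoxide opening at the tertiary carbon).** Hydride shift to the ketone, or capture of that ketone by 4, may dominate. The fallback sets out from 1 and comes back at 5; it builds the C3–C4 bond by carbonyl addition instead of the C4–C5 bond by epoxide opening. Chemoselective ozonolysis of the electron-rich 6,7-alkene of 1 (O3, CH2Cl2/pyridine, −78 °C) gives methyl (2E)-3-methyl-6-oxohex-2-enoate F1. Brown-type reverse prenylation with the antipode of B-prenyldiisopinocampheylborane that delivers the (6R)-alcohol (Et2O, −78 °C; NaBO3·4H2O work-up) gives methyl (2E,6R)-6-hydroxy-3,7,7-trimethylnona-2,8-dienoate F2. Hydroboration of the terminal vinyl group with 9-BBN and oxidation with NaBO3·4H2O give methyl (2E,6R)-6,9-dihydroxy-3,7,7-trimethylnon-2-enoate F3. TEMPO/PhI(OAc)2 closes the 1,4-diol to the lactone methyl (2E)-5-[(2R)-3,3-dimethyl-5-oxooxolan-2-yl]-3-methylpent-2-enoate F4. Addition of (E)-prop-1-enyllithium (1.05 equiv, THF, −78 °C) to the lactone carbonyl, which is more electrophilic than the β,β-disubstituted conjugated ester, gives 5 on work-up.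

**Step 4 (two-ring cycloaddition).** The enoate is β,β-disubstituted, enol silylation could occur at the γ-methyl instead of C5, the hydroxy ketone could silylate as its lactol, and the endo/exo and facial selectivities rest on modest conformational preferences. The fallback sets out from 5 and comes back at 7; it replaces the pericyclic step by a stepwise anionic annulation under thermodynamic control. Silylation of the alcohol alone (TBSOTf, 2,6-lutidine, CH2Cl2, −78 °C) gives methyl (2E,6R,10E)-6-(tert-butyldimethylsilyloxy)-3,7,7-trimethyl-9-oxododeca-2,10-dienoate F5. LiN(SiMe3)2 (THF, −78 to 0 °C) forms the α′-enolate, which adds 6-exo to the enoate (ring A); the resulting ester enolate adds 6-endo to the enone (ring B). This reversible double Michael sequence gives the trans-decalone methyl (1R,2R,4aS,6R,8aR)-6-(tert-butyldimethylsilyloxy)-2,5,5,8a-tetramethyl-4-oxodecahydronaphthalene-1-carboxylate F6, with C5 and C9 free to equilibrate. Kinetic enol silylation at the C7 methylene (KN(SiMe3)2, TBSCl, THF, −78 °C) then gives 7; any C8 epimer converges in step 7.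

**Step 6 (Mitsunobu at a primary carbon flanked by the quaternary C10).** Substitution at C11 may be too slow. The fallback sets out from 8 and comes back at 10; it forms the aryl–oxygen bond instead of the C11–oxygen bond. Cross-coupling of the alcohol 8 with commercial 7-bromocoumarin (Pd2(dba)3, tBuBrettPhos, Cs2CO3, PhMe, 90 °C; zerovalent palladium, so the silyl enol ether is not oxidised) gives 10 directly; no new compound is isolated on the way.

## Further compounds

F1 | step 3 | methyl (2E)-3-methyl-6-oxohex-2-enoate | COC(=O)/C=C(\C)CCC=O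
F2 | step 3 | methyl (2E,6R)-6-hydroxy-3,7,7-trimethylnona-2,8-dienoate | COC(=O)/C=C(\C)CC[C@@H](O)C(C)(C)C=C
F3 | step 3 | methyl (2E,6R)-6,9-dihydroxy-3,7,7-trimethylnon-2-enoate | COC(=O)/C=C(\C)CC[C@@H](O)C(C)(C)CCO
F4 | step 3 | methyl (2E)-5-[(2R)-3,3-dimethyl-5-oxooxolan-2-yl]-3-methylpent-2-enoate | COC(=O)/C=C(\C)CC[C@H]1OC(=O)CC1(C)C
F5 | step 4 | methyl (2E,6R,10E)-6-(tert-butyldimethylsilyloxy)-3,7,7-trimethyl-9-oxododeca-2,10-dienoate | COC(=O)/C=C(\C)CC[C@@H](O[Si](C)(C)C(C)(C)C)C(C)(C)CC(=O)/C=C/C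
F6 | step 4 | methyl (1R,2R,4aS,6R,8aR)-6-(tert-butyldimethylsilyloxy)-2,5,5,8a-tetramethyl-4-oxodecahydronaphthalene-1-carboxylate | C[C@@H]1CC(=O)[C@@H]2C(C)(C)[C@H](O[Si](C)(C)C(C)(C)C)CC[C@@]2(C)[C@@H]1C(=O)OC
F0 | step 6 | none | none
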